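The product is chains, and I want to know how many monomer units each one holds at the end.

- cedar: free monomer 2.0 mM; transfer agent 0.200 mM; initiator 0.20 mM; impurity 22 µM; time 10 s
- maple: free monomer 2.0 mM; transfer agent 0.200 mM; initiator 0.30 mM; impurity 22 µM; time 10 s

    living end + transfer agent → dead chain (k1 = 6980 M⁻¹ s⁻¹)
    free monomer + living end → monomer in chains + living end, rate k2*[living end]*[free monomer] (k2 = 12300 M⁻¹ s⁻¹)
    initiator + impurity → spent initiator (k3 = 6.56 × 10⁶ M⁻¹ s⁻¹)
    free monomer + initiator → living end + monomer in chains (k4 = 1020 M⁻¹ s⁻¹)

- which of the two ends with the longer chains by the average number of monomer units in a chain (chains begun, living or dead) ("neither" if they lie within 10 %) (cedar / maple / neither)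
- average number of monomer units in a chain (chains begun, living or dead) at the end, cedar
- average number of monomer units in a chain (chains begun, living or dead) at the end, maple

- the average divides the monomer in chains by the number of chains begun, living and dead together
- run time (cedar): 10 s

I start on the fastest rung. In cedar, impurity meets initiator with a half-life of 0.528 ms, while initiator meets free monomer with a half-life of 0.340 s. At the start, therefore, the step that begins chains uses initiator at 0.014 of the rate of the step with impurity. Impurity is the limiting reagent of its step, so it takes 22 µM of initiator almost at once. That leaves 0.178 mM in cedar and 0.278 mM in maple: this is the working initiator W, the initiator charge less the impurity charge.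

On the next rung, in cedar, chains start at that 0.340 s, free monomer would halve in 0.317 s if W stood entirely as living ends, and a living end halves against transfer agent in 0.50 s. These clocks lie too close to take one after another, so I reckon by balance. Chains begun equal W less the initiator still standing. Transfer agent turns a living end into a dead chain, and the average counts both, so one such event leaves the count as it is.

If free monomer and W both end up in chains, the length is ℓ = cM/W, which is 11.2 in cedar and 7.19 in maple. A chain cannot start without free monomer, so initiator may remain once monomer runs low, and I expect that in maple, with its larger W. I commit to cedar near its ℓ, maple somewhat above its ℓ, and cedar longer, since the ratio of the two W, 1.56, lies outside the margin of 10 %.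

The forecast says cedar, with 11.2 and 8.5, on the ground: “The same monomer is therefore shared among fewer chains in cedar”. The simulation gives cedar, with 11.2 for cedar and 8.64 for maple.

W less the initiator standing at the end gives 0.172 mM of chains begun in cedar and 0.231 mM in maple, where 15.6 % of the charged initiator remains and the length stands above ℓ. The gap comes from the difference in initiator charge: with that difference taken away, so that maple holds cedar's charge of initiator, maple's length moves from 8.64 to 11.2. In the neighbour charged with 0.050 mM of initiator, W is 0.0280 mM, and dead chains reach 0.0280 mM, so W gives the count. But 75.5 % of the free monomer stays unused there, and the length is 17.5.

Its constants were chosen freely.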